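## The problem

Compound 38 is a linear heptamer: seven benzene rings, lettered A to G, are held together only by six diaryl ether oxygens and carry eighteen free hydroxyl groups. Ring A is a 2,4,6-trihydroxyphenyl end, rings B and F are 4-aryloxy-3,5-dihydroxyphenoxy units, rings C and E are 2-aryloxy-3,4,5-trihydroxyphenoxy units, ring D is a 3-aryloxy-4,5-dihydroxyphenoxy unit and ring G is a 3,4,5-trihydroxyphenyl end. There is no stereocenter, so nothing has to be set or relayed; the task is purely regiochemical: which oxygen sits on which carbon, and how each bridge is made. Four bridges (A–B, C–D, E–F, F–G) join a carbon flanked by two oxygenated carbons to a carbon flanked by two CH groups, which suits copper coupling of a hindered phenol with an unhindered aryl halide; the D–E bridge joins two carbons with one ortho substituent each. The B–C bridge is the awkward one: its ring B carbon (B4) lies between the hydroxyl-bearing carbons B3 and B5, and its ring C carbon (C1) is next to the carbon carrying the ring D ether, so a coupling would be hindered on both sides. The free polyphenol, with pyrogallol- and catechol-type arrays, oxidises readily in air, above all in base, so every hydroxyl must stay masked to the last step and the unmasking must spare the diaryl ethers. What opens a way round the B–C bridge is the oxygen pattern of ring B: B1 (ether to ring A) lies between the CH carbons B2 and B6, and B3–OH is meta to that ether and ortho to the ring C ether at B4. This is the resorcinol monoether array that a cyclobutenone (supplying B3, B4, B5, B6) and an ynol ether (supplying B1, B2) give on benzannulation.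

## Retrosynthesis

**38 from 37.** The last move cuts eighteen O–alkyl bonds (seventeen methyl, one ethyl) and no skeletal bond. Methyl is preferred to benzyl because every ring building block is commercial as its methyl ether and methyl ethers pass unchanged through peracid, organolithium, ketene and copper chemistry. The single ethyl group is inherited from ethoxyacetylene 14 and falls to the same reagent. 37 is air-stable and chromatographable, so all handling problems of the polyphenol are confined to one step. The forward reaction must cleave every alkyl aryl ether and no diaryl ether, which is the normal behaviour of BBr3.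

**37 from 24 and 36.** The C–D bridge is cut between the ring C oxygen and carbon D1. It divides the heptamer into three and four rings and belongs to the favourable class: phenol 24 is hindered, but bromide 36 has two CH neighbours. Cutting B–C instead would be hindered on both sides; cutting D–E would put the halide next to a large aryloxy group. The forward step is an Ullmann coupling that must tolerate a doubly ortho-substituted phenoxide.

**36 from 32 and 35, and 35 from 33.** The D–E bridge is cut at carbon D5. Dihalide 35 carries iodide at D5 and bromide at D1, so the phenol 32 can be joined at iodine while the bromide is kept for the union with 24. 35 comes from 4-bromo-2-methoxyphenol 33 by iodination ortho to the hydroxyl (34) and methylation. The forward coupling must discriminate iodide from bromide.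

**32 from 27 and 30, and 30 from 28 and 29.** The E–F and F–G bridges are both of the hindered-phenol/unhindered-halide class. Bromophenol 28 and iodide 29 give bromide 30; phenol 27 and 30 give benzyl ether 31, whose hydrogenolysis frees the ring E oxygen (32) for the D–E bridge. All four pieces are one-ring compounds.

**27 from 8 via 25, and 8 from 7.** The ring E phenol 27 needs its free hydroxyl between a benzyloxy and a methoxy group. Ortho-formylation of 3,4,5-trimethoxyphenol 7 gives aldehyde 8; benzylation (25) and Baeyer–Villiger oxidation turn the formyl carbon into that hydroxyl. Aldehyde 8 also serves ring C (below), where the order of alkylation and oxidation is reversed to give the regioisomeric protection pattern.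

**24 from 22 via 23.** No skeletal bond is cut: the phenol made in the key step is methylated (23) and the ring C benzyl ether is removed by hydrogenolysis (24). This leaves exactly one free hydroxyl, the hindered ring C oxygen needed for the union.

**22 from 17 and 6 (key disconnection).** Ring B is taken apart at B2–B3 and B1–B6, two carbon–carbon bonds, into cyclobutenone 17 and aryl ynol ether 6. Against cutting either ring B ether, this leaves both ethers intact: the ring C oxygen sits on an sp3 carbon of 17 and the ring A oxygen on an sp carbon of 6, and neither needs an aryl–oxygen coupling. The three-ring phenol is reduced to two one-ring pieces. The forward reaction must add the ketene regioselectively to the alkyne and keep 6 alive at the temperature at which 17 opens.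

**6 from 1 and 2.** The ring A oxygen–alkyne bond is traced to 2,4,6-trimethoxyphenol 1 and trichloroethylene 2 through dichlorovinyl ether 4. This is phenoxide chemistry at a linear electrophile, so the two ortho methoxy groups do not interfere.

**17 from 13 and 14, and 13 from 8.** The four-membered ring is cut into the aryloxyketene derived from acid 13 and ethoxyacetylene 14. Acid 13 comes from aldehyde 8 by O-alkylation with methyl bromoacetate (9), Baeyer–Villiger oxidation (11), benzylation (12) and saponification. The forward cycloaddition must place ethoxy at C3 and aryloxy at C4, as the polarity of ketene and ynol ether dictates.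

## Roads not taken

Alternative 1: Both ether bonds of ring D are cut and ring D is supplied as 2,4,6-trifluorobenzaldehyde A1. In the forward step a hindered ring C phenoxide of the type of 24 would displace the para fluoride and the ring E phenoxide of 32 one ortho fluoride, giving the fluoro aldehyde heptamer A2. Nucleophilic aromatic substitution is little troubled by ortho substituents on the phenoxide, needs no metal, and the formyl group later becomes the D4 hydroxyl by Dakin oxidation. The weak points are the para/ortho selectivity of the first substitution (two ortho fluorides sit next to the activating carbonyl), the slower second substitution on a ring already carrying an aryloxy donor, and the leftover fluoride at D3, which must be exchanged for oxygen before the Dakin step. These add operations on the heptamer itself. For uniting the two arms this road is as good as or better than steps 19 and 20 of the chosen plan, since it avoids both the iodide/bromide discrimination and the hindered copper coupling. Against it the chosen plan sets site selection by halogen identity rather than ring position, no oxidation-state adjustment after the union, and above all a solution to the B–C bridge, which Alternative 1 leaves untouched because it presupposes the three-ring arm.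

Alternative 2: Ring C is cut internally and built by ring expansion of the squarate-derived cyclobutenone A3. Its 4π opening and 6π closure would give hydroquinone A4 with the ring B ether already in place. This is a thoroughly precedented rearrangement, more so than step 9, it makes the most oxygenated ring in one step, and it also sidesteps the doubly hindered B–C coupling. Its weak points lie around the key step. The vinyl nucleophile needed for A3 is a (Z)-2-aryloxyvinyl metal carrying rings A and B, a species prone to eliminate phenoxide, and its A–B ether must first be made by a hindered coupling. A4 has two free hydroxyls that must be told apart, the hindered one being kept for ring D, and it oxidises readily to the quinone. The chosen plan sets against the stronger precedent a product with a single phenol that needs no differentiation, a ring C phenol unmasked at will by hydrogenolysis, and formation of both ring B ethers without any aryl–oxygen coupling. Step counts are comparable.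

Alternative 3: Eleven aryl carbon–oxygen bonds are cut at once: the undecaformyl heptaaryl ether A5 would be converted by elevenfold Dakin oxidation into undecaphenol A6. The attraction is that each formyl group activates a fluoroarene for metal-free ether formation, so all six bridges, hindered or not, could come from substitution chemistry. In that respect it is better than the copper couplings of steps 15 and 20. The weak points are severe for this target. Eleven oxidations must all succeed on one molecule. Rings carrying two formyl groups become electron-rich phenols after the first oxidation and are then open to over-oxidation by the peracid. The formyl fluoroarene building blocks are not commercial. A6 still carries seven methyl ethers, so the global dealkylation is not saved. The chosen plan sets against it a key step that forms two carbon–carbon bonds on a three-ring intermediate early in the route, where a failure costs little, and far fewer steps to the building blocks.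

Key step: step 9

Assumption: the target is taken as drawn, an achiral octadecahydroxy heptaaryl hexaether, and cyclobutenone 17 is used as the racemate because its only stereocenter disappears on aromatisation.

## Route

Step 1
Reactants: 1 2,4,6-trimethoxyphenol; 2 trichloroethylene
Product: 4 2-{[(E)-1,2-dichloroethenyl]oxy}-1,3,5-trimethoxybenzene, via dichloroacetylene 3 (not isolated)
Conditions: K2CO3, DMF, 70 °C
Reagents that add atoms: none
Why: Base removes HCl from 2 and the phenoxide adds anti to the resulting dichloroacetylene, the standard route to aryl (E)-1,2-dichlorovinyl ethers; attack on a linear alkyne is not hindered by the two ortho methoxy groups.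

Step 2
Reactants: 4 2-{[(E)-1,2-dichloroethenyl]oxy}-1,3,5-trimethoxybenzene
Product: 6 2-(ethynyloxy)-1,3,5-trimethoxybenzene, via lithium aryloxyacetylide 5 (not isolated)
Conditions: n-BuLi (2.2 equiv), THF, −78 → −40 °C; then H2O, −78 °C
Reagents that add atoms: none
Why: Elimination of HCl and chlorine–lithium exchange convert dichlorovinyl ethers into lithium alkoxyacetylides (established ynol ether synthesis); cold protonation should give the terminal aryl ynol ether, which is used promptly.

Step 3
Reactants: 7 3,4,5-trimethoxyphenol
Product: 8 6-hydroxy-2,3,4-trimethoxybenzaldehyde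
Conditions: MgCl2, Et3N, (CH2O)n, MeCN, reflux; aq. HCl work-up
Reagents that add atoms: paraformaldehyde (as formaldehyde), C=O
Why: Magnesium phenoxide-directed ortho-formylation; the two free positions of 7 are equivalent and both ortho to the hydroxyl, and the formyl group deactivates the ring against a second reaction.

Step 4
Reactants: 8 6-hydroxy-2,3,4-trimethoxybenzaldehyde
Product: 9 methyl 2-(2-formyl-3,4,5-trimethoxyphenoxy)acetate
Conditions: BrCH2CO2Me, K2CO3, acetone, 40 °C
Reagents that add atoms: methyl bromoacetate, COC(=O)CBr
Why: Williamson alkylation of the salicylaldehyde-type phenol puts the two-carbon ketene precursor on the oxygen that becomes the B–C bridge; the mild temperature avoids base-induced aldol closure to a benzofuran.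

Step 5
Reactants: 9 methyl 2-(2-formyl-3,4,5-trimethoxyphenoxy)acetate
Product: 11 methyl 2-(2-hydroxy-3,4,5-trimethoxyphenoxy)acetate, via aryl formate 10 (not isolated)
Conditions: mCPBA, CH2Cl2, 0 °C → rt; then K2CO3 (cat.), MeOH, 0 °C
Reagents that add atoms: 3-chloroperoxybenzoic acid, O=C(OO)c1cccc(Cl)c1
Why: Baeyer–Villiger oxidation in which the electron-rich tetraoxygenated aryl group migrates in preference to hydrogen; the formate is cleaved by methanolysis, under which the methyl ester exchanges only with itself.

Step 6
Reactants: 11 methyl 2-(2-hydroxy-3,4,5-trimethoxyphenoxy)acetate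
Product: 12 methyl 2-[2-(benzyloxy)-3,4,5-trimethoxyphenoxy]acetate
Conditions: BnBr, K2CO3, acetone, reflux
Reagents that add atoms: benzyl bromide, BrCc1ccccc1
Why: Williamson benzylation of the only phenol; benzyl survives ketene formation and heating and is later removed by hydrogenolysis without touching the alkyl ethers that must last to the end.

Step 7
Reactants: 12 methyl 2-[2-(benzyloxy)-3,4,5-trimethoxyphenoxy]acetate
Product: 13 2-[2-(benzyloxy)-3,4,5-trimethoxyphenoxy]acetic acid
Conditions: LiOH, THF–H2O, rt; then aq. HCl
Reagents that add atoms: lithium hydroxide, [Li+].[OH-]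
Why: Ordinary saponification of an aryloxyacetate; no other group in 12 is base-labile.

Step 8
Reactants: 13 2-[2-(benzyloxy)-3,4,5-trimethoxyphenoxy]acetic acid; 14 ethoxyacetylene
Product: 17 4-[2-(benzyloxy)-3,4,5-trimethoxyphenoxy]-3-ethoxycyclobut-2-en-1-one (racemic), via acid chloride 15 (not isolated), via aryloxyketene 16 (not isolated)
Conditions: (COCl)2, cat. DMF, CH2Cl2, 0 °C → rt, evaporate; then 14 (3 equiv), Et3N, Et2O, 0 °C → rt
Reagents that add atoms: none
Why: Dehydrochlorination of the aryloxyacetyl chloride gives an electrophilic aryloxyketene that undergoes [2+2] cycloaddition with the ynol ether (ketene–alkoxyalkyne route to 3-alkoxycyclobutenones); the terminal alkyne carbon bonds to the ketene carbonyl carbon, so ethoxy ends at C3 and aryloxy at C4. The one stereocenter forms racemic and is erased in step 9.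

Step 9
Reactants: 17 4-[2-(benzyloxy)-3,4,5-trimethoxyphenoxy]-3-ethoxycyclobut-2-en-1-one (racemic); 6 2-(ethynyloxy)-1,3,5-trimethoxybenzene
Product: 22 2-[2-(benzyloxy)-3,4,5-trimethoxyphenoxy]-3-ethoxy-5-(2,4,6-trimethoxyphenoxy)phenol, via vinylketene 18 (not isolated), via 4-vinylcyclobutenone 19 (not isolated), via dienylketene 20 (not isolated), via cyclohexadienone 21 (not isolated)
Conditions: 6 (2 equiv), toluene, 80 → 110 °C, sealed tube, Ar
Reagents that add atoms: none
Why: Heating opens 17 by conrotatory 4π cleavage of the C1–C4 bond, the aryloxy donor turning outward, to give vinylketene 18. The ketene C=C of 18 adds to 6 in a [2+2] cycloaddition polarised so that the nucleophilic terminal alkyne carbon bonds to the ketene carbonyl carbon, giving the four-membered adduct 19. A second, reversible 4π opening gives dienylketene 20; only the isomer with the ketene and the alkoxyvinyl arm cis on the central double bond reacts further, so the equilibrium drains through it. Ring B is then closed by thermal disrotatory 6π electrocyclisation of 20, which joins the ketene carbon to the aryloxy-bearing terminus in a six-membered ring, and cyclohexadienone 21 tautomerises irreversibly to phenol 22. The closest known reaction type is the Danheiser benzannulation of cyclobutenones, 3-alkoxy ones included, with alkoxy- and siloxyalkynes to resorcinol monoethers; the aryl ynol ether and the 4-aryloxy group are new members of these substrate classes. No stereocenter survives: the sp3 centres of 17, 19 and 21 are racemic and vanish on aromatisation. Only regioselectivity is needed, and the donor oxygen of 6 secures it by placing the ring A ether meta to the new hydroxyl and para to the ring C ether. Excess 6 lets the alkyne rather than the product phenol trap 18, and 6 has no β-hydrogen, so the retro-ene loss that limits alkyl ynol ethers cannot occur.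

Step 10
Reactants: 22 2-[2-(benzyloxy)-3,4,5-trimethoxyphenoxy]-3-ethoxy-5-(2,4,6-trimethoxyphenoxy)phenol
Product: 23 2-(benzyloxy)-1-[2-ethoxy-6-methoxy-4-(2,4,6-trimethoxyphenoxy)phenoxy]-3,4,5-trimethoxybenzene
Conditions: MeI, K2CO3, acetone, reflux
Reagents that add atoms: iodomethane, CI
Why: Williamson methylation of the single phenol; capping it ensures that only the ring C oxygen is free after the next step.

Step 11
Reactants: 23 2-(benzyloxy)-1-[2-ethoxy-6-methoxy-4-(2,4,6-trimethoxyphenoxy)phenoxy]-3,4,5-trimethoxybenzene
Product: 24 6-[2-ethoxy-6-methoxy-4-(2,4,6-trimethoxyphenoxy)phenoxy]-2,3,4-trimethoxyphenol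
Conditions: H2 (1 atm), Pd/C, EtOAc–EtOH, rt
Reagents that add atoms: none
Why: Hydrogenolysis of the benzyl ether; alkyl aryl and diaryl ethers are inert and no halogen is present.

Step 12
Reactants: 8 6-hydroxy-2,3,4-trimethoxybenzaldehyde
Product: 25 6-(benzyloxy)-2,3,4-trimethoxybenzaldehyde
Conditions: BnBr, K2CO3, DMF, 50 °C
Reagents that add atoms: benzyl bromide, BrCc1ccccc1
Why: Williamson benzylation; here the original phenol oxygen is capped, so the oxygen introduced in step 13 becomes the free hindered phenol of ring E, the regioisomeric outcome to steps 4–6.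

Step 13
Reactants: 25 6-(benzyloxy)-2,3,4-trimethoxybenzaldehyde
Product: 27 6-(benzyloxy)-2,3,4-trimethoxyphenol, via aryl formate 26 (not isolated)
Conditions: mCPBA, CH2Cl2, 0 °C → rt; then K2CO3 (cat.), MeOH, 0 °C
Reagents that add atoms: 3-chloroperoxybenzoic acid, O=C(OO)c1cccc(Cl)c1
Why: Baeyer–Villiger oxidation with migration of the electron-rich aryl group, then methanolysis of the formate; benzyl and methyl ethers are unaffected.

Step 14
Reactants: 28 4-bromo-2,6-dimethoxyphenol; 29 5-iodo-1,2,3-trimethoxybenzene
Product: 30 5-bromo-1,3-dimethoxy-2-(3,4,5-trimethoxyphenoxy)benzene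
Conditions: 29 (1.3 equiv), CuI (10 mol%), picolinic acid (20 mol%), K3PO4, DMSO, 80 °C
Reagents that add atoms: none
Why: Ullmann diaryl ether coupling of a hindered phenoxide with an iodide flanked by two CH groups; the C–I bond reacts much faster than C–Br, and the bromide of 28 is further deactivated by its para phenoxide oxygen.

Step 15
Reactants: 27 6-(benzyloxy)-2,3,4-trimethoxyphenol; 30 5-bromo-1,3-dimethoxy-2-(3,4,5-trimethoxyphenoxy)benzene
Product: 31 1-(benzyloxy)-2-[3,5-dimethoxy-4-(3,4,5-trimethoxyphenoxy)phenoxy]-3,4,5-trimethoxybenzene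
Conditions: CuI (20 mol%), picolinic acid (40 mol%), K3PO4, DMSO, 100 °C, Ar
Reagents that add atoms: none
Why: Ullmann coupling of a doubly ortho-substituted phenoxide with an unhindered bromide under the picolinic acid-ligated CuI system used for hindered diaryl ethers; it also serves as a model for step 20.

Step 16
Reactants: 31 1-(benzyloxy)-2-[3,5-dimethoxy-4-(3,4,5-trimethoxyphenoxy)phenoxy]-3,4,5-trimethoxybenzene
Product: 32 2-[3,5-dimethoxy-4-(3,4,5-trimethoxyphenoxy)phenoxy]-3,4,5-trimethoxyphenol
Conditions: H2 (1 atm), Pd/C, EtOAc–EtOH, rt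
Reagents that add atoms: none
Why: Hydrogenolysis of the benzyl ether; the bromide of 30 has already been consumed, so nothing else is reducible.

Step 17
Reactants: 33 4-bromo-2-methoxyphenol
Product: 34 4-bromo-2-iodo-6-methoxyphenol
Conditions: I2, NaHCO3, THF–H2O, rt
Reagents that add atoms: iodine, II
Why: Electrophilic iodination of the phenoxide; the para position is blocked by bromine and the hydroxyl outranks the methoxy group, so iodine enters the free ortho position, as in the iodination of vanillin.

Step 18
Reactants: 34 4-bromo-2-iodo-6-methoxyphenol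
Product: 35 5-bromo-1-iodo-2,3-dimethoxybenzene
Conditions: MeI, K2CO3, acetone, reflux
Reagents that add atoms: iodomethane, CI
Why: Williamson methylation of the phenol.

Step 19
Reactants: 32 2-[3,5-dimethoxy-4-(3,4,5-trimethoxyphenoxy)phenoxy]-3,4,5-trimethoxyphenol; 35 5-bromo-1-iodo-2,3-dimethoxybenzene
Product: 36 5-bromo-1-{2-[3,5-dimethoxy-4-(3,4,5-trimethoxyphenoxy)phenoxy]-3,4,5-trimethoxyphenoxy}-2,3-dimethoxybenzene
Conditions: 35 (1.5 equiv), CuI (10 mol%), picolinic acid (20 mol%), K3PO4, DMSO, 70 °C, Ar
Reagents that add atoms: none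
Why: Ullmann coupling at the C–I bond, which monovalent copper activates far more readily than the C–Br bond; mild temperature and excess 35 should keep the bromide for step 20 and suppress double substitution.

Step 20
Reactants: 24 6-[2-ethoxy-6-methoxy-4-(2,4,6-trimethoxyphenoxy)phenoxy]-2,3,4-trimethoxyphenol; 36 5-bromo-1-{2-[3,5-dimethoxy-4-(3,4,5-trimethoxyphenoxy)phenoxy]-3,4,5-trimethoxyphenoxy}-2,3-dimethoxybenzene
Product: 37 2-{4-[2-(3-{2-[3,5-dimethoxy-4-(3,4,5-trimethoxyphenoxy)phenoxy]-3,4,5-trimethoxyphenoxy}-4,5-dimethoxyphenoxy)-3,4,5-trimethoxyphenoxy]-3-ethoxy-5-methoxyphenoxy}-1,3,5-trimethoxybenzene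
Conditions: CuI (20 mol%), picolinic acid (40 mol%), K3PO4, DMSO, 100 °C, Ar
Reagents that add atoms: none
Why: Ullmann coupling of the hindered ring C phenoxide with the ring D bromide, which is flanked by two CH groups; it is the same hindered-phenol/unhindered-halide pairing as step 15.

Step 21
Reactants: 37 2-{4-[2-(3-{2-[3,5-dimethoxy-4-(3,4,5-trimethoxyphenoxy)phenoxy]-3,4,5-trimethoxyphenoxy}-4,5-dimethoxyphenoxy)-3,4,5-trimethoxyphenoxy]-3-ethoxy-5-methoxyphenoxy}-1,3,5-trimethoxybenzene
Product: 38 2-{4-[2-(3-{2-[3,5-dihydroxy-4-(3,4,5-trihydroxyphenoxy)phenoxy]-3,4,5-trihydroxyphenoxy}-4,5-dihydroxyphenoxy)-3,4,5-trihydroxyphenoxy]-3,5-dihydroxyphenoxy}benzene-1,3,5-triol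
Conditions: BBr3 (excess), CH2Cl2, −78 °C → rt; then degassed ice-water, 0 °C; isolation under Ar
Reagents that add atoms: none
Why: Lewis acid dealkylation: BBr3 cleaves methyl and ethyl aryl ethers through bromide attack on the alkyl carbon and leaves diaryl ethers, which have no such carbon, intact; this is the usual final step for O-methylated oligo(aryl ether) polyphenols.

## Compound list

1 | 2,4,6-trimethoxyphenol | COc1cc(OC)c(O)c(OC)c1 | starting material
2 | trichloroethylene | ClC=C(Cl)Cl | starting material
3 | dichloroacetylene, formed and consumed in the flask | ClC#CCl | intermediate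
4 | 2-{[(E)-1,2-dichloroethenyl]oxy}-1,3,5-trimethoxybenzene | COc1cc(OC)c(O/C(Cl)=C\Cl)c(OC)c1 | intermediate
5 | lithium 2-(2,4,6-trimethoxyphenoxy)ethynide, formed and consumed in the flask | [Li]C#COc1c(OC)cc(OC)cc1OC | intermediate
6 | 2-(ethynyloxy)-1,3,5-trimethoxybenzene | COc1cc(OC)c(OC#C)c(OC)c1 | intermediate
7 | 3,4,5-trimethoxyphenol | COc1cc(O)cc(OC)c1OC | starting material
8 | 6-hydroxy-2,3,4-trimethoxybenzaldehyde | COc1cc(O)c(C=O)c(OC)c1OC | intermediate
9 | methyl 2-(2-formyl-3,4,5-trimethoxyphenoxy)acetate | COC(=O)COc1cc(OC)c(OC)c(OC)c1C=O | intermediate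
10 | methyl 2-[2-(formyloxy)-3,4,5-trimethoxyphenoxy]acetate, formed and consumed in the flask | COC(=O)COc1cc(OC)c(OC)c(OC)c1OC=O | intermediate
11 | methyl 2-(2-hydroxy-3,4,5-trimethoxyphenoxy)acetate | COC(=O)COc1cc(OC)c(OC)c(OC)c1O | intermediate
12 | methyl 2-[2-(benzyloxy)-3,4,5-trimethoxyphenoxy]acetate | COC(=O)COc1cc(OC)c(OC)c(OC)c1OCc1ccccc1 | intermediate
13 | 2-[2-(benzyloxy)-3,4,5-trimethoxyphenoxy]acetic acid | OC(=O)COc1cc(OC)c(OC)c(OC)c1OCc1ccccc1 | intermediate
14 | ethoxyacetylene | CCOC#C | starting material
15 | 2-[2-(benzyloxy)-3,4,5-trimethoxyphenoxy]acetyl chloride, formed and consumed in the flask | ClC(=O)COc1cc(OC)c(OC)c(OC)c1OCc1ccccc1 | intermediate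
16 | 2-[2-(benzyloxy)-3,4,5-trimethoxyphenoxy]ethen-1-one (aryloxyketene), formed and consumed in the flask | O=C=COc1cc(OC)c(OC)c(OC)c1OCc1ccccc1 | intermediate
17 | 4-[2-(benzyloxy)-3,4,5-trimethoxyphenoxy]-3-ethoxycyclobut-2-en-1-one (racemic) | CCOC1=CC(=O)C1Oc1cc(OC)c(OC)c(OC)c1OCc1ccccc1 | intermediate
18 | (3Z)-4-[2-(benzyloxy)-3,4,5-trimethoxyphenoxy]-3-ethoxybuta-1,3-dien-1-one, formed and consumed in the flask | O=C=C/C(OCC)=C/Oc1cc(OC)c(OC)c(OC)c1OCc1ccccc1 | intermediate
19 | 4-{(Z)-2-[2-(benzyloxy)-3,4,5-trimethoxyphenoxy]-1-ethoxyethenyl}-3-(2,4,6-trimethoxyphenoxy)cyclobut-2-en-1-one (racemic), formed and consumed in the flask | O=C1C=C(Oc2c(OC)cc(OC)cc2OC)C1/C(OCC)=C/Oc1cc(OC)c(OC)c(OC)c1OCc1ccccc1 | intermediate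
20 | (3E,5Z)-6-[2-(benzyloxy)-3,4,5-trimethoxyphenoxy]-5-ethoxy-3-(2,4,6-trimethoxyphenoxy)hexa-1,3,5-trien-1-one, formed and consumed in the flask | O=C=C/C(Oc1c(OC)cc(OC)cc1OC)=C\C(OCC)=C\Oc1cc(OC)c(OC)c(OC)c1OCc1ccccc1 | intermediate
21 | 6-[2-(benzyloxy)-3,4,5-trimethoxyphenoxy]-5-ethoxy-3-(2,4,6-trimethoxyphenoxy)cyclohexa-2,4-dien-1-one (racemic), formed and consumed in the flask | O=C1C=C(Oc2c(OC)cc(OC)cc2OC)C=C(OCC)C1Oc1cc(OC)c(OC)c(OC)c1OCc1ccccc1 | intermediate
22 | 2-[2-(benzyloxy)-3,4,5-trimethoxyphenoxy]-3-ethoxy-5-(2,4,6-trimethoxyphenoxy)phenol | COc1cc(OC)c(Oc2cc(O)c(Oc3cc(OC)c(OC)c(OC)c3OCc3ccccc3)c(OCC)c2)c(OC)c1 | intermediate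
23 | 2-(benzyloxy)-1-[2-ethoxy-6-methoxy-4-(2,4,6-trimethoxyphenoxy)phenoxy]-3,4,5-trimethoxybenzene | COc1cc(OC)c(Oc2cc(OC)c(Oc3cc(OC)c(OC)c(OC)c3OCc3ccccc3)c(OCC)c2)c(OC)c1 | intermediate
24 | 6-[2-ethoxy-6-methoxy-4-(2,4,6-trimethoxyphenoxy)phenoxy]-2,3,4-trimethoxyphenol | COc1cc(OC)c(Oc2cc(OC)c(Oc3cc(OC)c(OC)c(OC)c3O)c(OCC)c2)c(OC)c1 | intermediate
25 | 6-(benzyloxy)-2,3,4-trimethoxybenzaldehyde | COc1cc(OCc2ccccc2)c(C=O)c(OC)c1OC | intermediate
26 | 6-(benzyloxy)-2,3,4-trimethoxyphenyl formate, formed and consumed in the flask | COc1cc(OCc2ccccc2)c(OC=O)c(OC)c1OC | intermediate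
27 | 6-(benzyloxy)-2,3,4-trimethoxyphenol | COc1cc(OCc2ccccc2)c(O)c(OC)c1OC | intermediate
28 | 4-bromo-2,6-dimethoxyphenol | COc1cc(Br)cc(OC)c1O | starting material
29 | 5-iodo-1,2,3-trimethoxybenzene | COc1cc(I)cc(OC)c1OC | starting material
30 | 5-bromo-1,3-dimethoxy-2-(3,4,5-trimethoxyphenoxy)benzene | COc1cc(Br)cc(OC)c1Oc1cc(OC)c(OC)c(OC)c1 | intermediate
31 | 1-(benzyloxy)-2-[3,5-dimethoxy-4-(3,4,5-trimethoxyphenoxy)phenoxy]-3,4,5-trimethoxybenzene | COc1cc(OCc2ccccc2)c(Oc2cc(OC)c(Oc3cc(OC)c(OC)c(OC)c3)c(OC)c2)c(OC)c1OC | intermediate
32 | 2-[3,5-dimethoxy-4-(3,4,5-trimethoxyphenoxy)phenoxy]-3,4,5-trimethoxyphenol | COc1cc(O)c(Oc2cc(OC)c(Oc3cc(OC)c(OC)c(OC)c3)c(OC)c2)c(OC)c1OC | intermediate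
33 | 4-bromo-2-methoxyphenol | COc1cc(Br)ccc1O | starting material
34 | 4-bromo-2-iodo-6-methoxyphenol | COc1cc(Br)cc(I)c1O | intermediate
35 | 5-bromo-1-iodo-2,3-dimethoxybenzene | COc1cc(Br)cc(I)c1OC | intermediate
36 | 5-bromo-1-{2-[3,5-dimethoxy-4-(3,4,5-trimethoxyphenoxy)phenoxy]-3,4,5-trimethoxyphenoxy}-2,3-dimethoxybenzene | COc1cc(Br)cc(Oc2cc(OC)c(OC)c(OC)c2Oc2cc(OC)c(Oc3cc(OC)c(OC)c(OC)c3)c(OC)c2)c1OC | intermediate
37 | 2-{4-[2-(3-{2-[3,5-dimethoxy-4-(3,4,5-trimethoxyphenoxy)phenoxy]-3,4,5-trimethoxyphenoxy}-4,5-dimethoxyphenoxy)-3,4,5-trimethoxyphenoxy]-3-ethoxy-5-methoxyphenoxy}-1,3,5-trimethoxybenzene | COc1cc(OC)c(Oc2cc(OC)c(Oc3cc(OC)c(OC)c(OC)c3Oc3cc(OC)c(OC)c(Oc4cc(OC)c(OC)c(OC)c4Oc4cc(OC)c(Oc5cc(OC)c(OC)c(OC)c5)c(OC)c4)c3)c(OCC)c2)c(OC)c1 | intermediate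
38 | 2-{4-[2-(3-{2-[3,5-dihydroxy-4-(3,4,5-trihydroxyphenoxy)phenoxy]-3,4,5-trihydroxyphenoxy}-4,5-dihydroxyphenoxy)-3,4,5-trihydroxyphenoxy]-3,5-dihydroxyphenoxy}benzene-1,3,5-triol (CNP0130704.0) | Oc1cc(O)c(Oc2cc(O)c(Oc3cc(O)c(O)c(O)c3Oc3cc(O)c(O)c(Oc4cc(O)c(O)c(O)c4Oc4cc(O)c(Oc5cc(O)c(O)c(O)c5)c(O)c4)c3)c(O)c2)c(O)c1 | target

## Step count and risks

Total step count: 21. Longest linear sequence: 11 steps (steps 3 to 11, then 20 and 21, from 3,4,5-trimethoxyphenol 7).

**Step 9 (key step).** The most likely failure is thermal polymerisation of the aryl ynol ether 6 before cyclobutenone 17 has opened. A second risk is consumption of vinylketene 18 by acylation of the product phenol or by self-reaction, because the 3-ethoxy donor raises the opening temperature of 17. Fallback: starting from 17, the benzannulation is run with ethynyloxytri(propan-2-yl)silane, a siloxyalkyne of the class for which this reaction is established, to give 2-[2-(benzyloxy)-3,4,5-trimethoxyphenoxy]-3-ethoxy-5-{[tri(propan-2-yl)silyl]oxy}phenol F1. Methylation with MeI and K2CO3 gives {4-[2-(benzyloxy)-3,4,5-trimethoxyphenoxy]-3-ethoxy-5-methoxyphenoxy}tri(propan-2-yl)silane F2, and fluoride (Bu4NF, THF) frees 4-[2-(benzyloxy)-3,4,5-trimethoxyphenoxy]-3-ethoxy-5-methoxyphenol F3. This unhindered phenol is then coupled with commercial 2-iodo-1,3,5-trimethoxybenzene (CuI, picolinic acid, K3PO4, DMSO), and the route is rejoined at 23. Ring B is still built by the same two bond formations; only the A–B ether is deferred to a coupling.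

**Step 8.** Oligomerisation of the aryloxyketene 16 may outrun its cycloaddition to ethoxyacetylene, and the vinylogous ester 17 may hydrolyse during isolation. Fallback: starting from acid 13 (through 15 and 16 as before), the ketene is trapped with the far more reactive 1,1-diethoxyethene to give 2-[2-(benzyloxy)-3,4,5-trimethoxyphenoxy]-3,3-diethoxycyclobutan-1-one F4. Mild acid-induced loss of ethanol toward the unsubstituted methylene, the kinetically favoured direction, returns to 17; the position of the double bond must be checked before the material is used in step 9.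

**Step 20.** The large, doubly ortho-substituted phenoxide of 24 may add too slowly to the electron-rich bromide 36, so that hydrodebromination of 36 and oxidative loss of 24 take over. Fallback: starting from 36, a copper-catalysed aromatic Finkelstein exchange (CuI, N,N'-dimethylethane-1,2-diamine, NaI, dioxane, 110 °C) gives the iodide 1-{2-[3,5-dimethoxy-4-(3,4,5-trimethoxyphenoxy)phenoxy]-3,4,5-trimethoxyphenoxy}-5-iodo-2,3-dimethoxybenzene F6. This couples with 24 at lower temperature under the conditions of step 14 and returns to 37.

**Step 21.** Eighteen ether cleavages must all go to completion, and the freed polyphenol may be lost by air oxidation or on chromatography during isolation. Fallback: starting from 37, the crude dealkylation product is acetylated at once (Ac2O, pyridine) to the octadecaacetate of 38 F7, which is stable and can be purified on silica. Acid-catalysed methanolysis (HCl in degassed MeOH) then releases 38 without passing through oxidation-prone phenoxides.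

**Step 19.** Discrimination between the two halogens of 35 may be incomplete, leading to substitution at bromine or double substitution and loss of the handle for step 20. Fallback: starting from 35, iodine–magnesium exchange (iPrMgCl·LiCl, THF, −20 °C), which leaves aryl bromides untouched, followed by B(OMe)3 and aqueous acid gives (5-bromo-2,3-dimethoxyphenyl)boronic acid F5. Chan–Lam coupling of F5 with 32 (Cu(OAc)2, pyridine, air, CH2Cl2, rt), which cannot engage the bromide, returns to 36.

**Step 14.** Self-condensation of bromophenol 28 through its own bromide may compete with coupling to iodide 29. Fallback: starting from 28, a Chan–Lam coupling with commercial (3,4,5-trimethoxyphenyl)boronic acid (Cu(OAc)2, pyridine, air, CH2Cl2, rt) forms the same ether by an oxidative mechanism that does not touch aryl bromides, and returns to 30 without any new intermediate.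

## Further compounds

F1 | step 9 | 2-[2-(benzyloxy)-3,4,5-trimethoxyphenoxy]-3-ethoxy-5-{[tri(propan-2-yl)silyl]oxy}phenol | CCOc1cc(O[Si](C(C)C)(C(C)C)C(C)C)cc(O)c1Oc1cc(OC)c(OC)c(OC)c1OCc1ccccc1
F2 | step 9 | {4-[2-(benzyloxy)-3,4,5-trimethoxyphenoxy]-3-ethoxy-5-methoxyphenoxy}tri(propan-2-yl)silane | CCOc1cc(O[Si](C(C)C)(C(C)C)C(C)C)cc(OC)c1Oc1cc(OC)c(OC)c(OC)c1OCc1ccccc1
F3 | step 9 | 4-[2-(benzyloxy)-3,4,5-trimethoxyphenoxy]-3-ethoxy-5-methoxyphenol | CCOc1cc(O)cc(OC)c1Oc1cc(OC)c(OC)c(OC)c1OCc1ccccc1
F4 | step 8 | 2-[2-(benzyloxy)-3,4,5-trimethoxyphenoxy]-3,3-diethoxycyclobutan-1-one (racemic) | CCOC1(OCC)CC(=O)C1Oc1cc(OC)c(OC)c(OC)c1OCc1ccccc1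
F0 | step 14 | none | none
F5 | step 19 | (5-bromo-2,3-dimethoxyphenyl)boronic acid | COc1cc(Br)cc(B(O)O)c1OC
F6 | step 20 | 1-{2-[3,5-dimethoxy-4-(3,4,5-trimethoxyphenoxy)phenoxy]-3,4,5-trimethoxyphenoxy}-5-iodo-2,3-dimethoxybenzene | COc1cc(I)cc(Oc2cc(OC)c(OC)c(OC)c2Oc2cc(OC)c(Oc3cc(OC)c(OC)c(OC)c3)c(OC)c2)c1OC
F7 | step 21 | octadecaacetate of 38 | CC(=O)Oc1cc(OC(C)=O)c(Oc2cc(OC(C)=O)c(Oc3cc(OC(C)=O)c(OC(C)=O)c(OC(C)=O)c3Oc3cc(OC(C)=O)c(OC(C)=O)c(Oc4cc(OC(C)=O)c(OC(C)=O)c(OC(C)=O)c4Oc4cc(OC(C)=O)c(Oc5cc(OC(C)=O)c(OC(C)=O)c(OC(C)=O)c5)c(OC(C)=O)c4)c3)c(OC(C)=O)c2)c(OC(C)=O)c1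
A1 | alternative 1 | 2,4,6-trifluorobenzaldehyde | O=Cc1c(F)cc(F)cc1F
A2 | alternative 1 | heptameric 2,4-bis(aryloxy)-6-fluorobenzaldehyde (ring D as fluoro aldehyde, all other oxygens methylated) | COc1cc(OC)c(Oc2cc(OC)c(Oc3cc(OC)c(OC)c(OC)c3Oc3cc(F)c(C=O)c(Oc4cc(OC)c(OC)c(OC)c4Oc4cc(OC)c(Oc5cc(OC)c(OC)c(OC)c5)c(OC)c4)c3)c(OC)c2)c(OC)c1
A3 | alternative 2 | 4-{(Z)-2-[2,6-dimethoxy-4-(2,4,6-trimethoxyphenoxy)phenoxy]ethenyl}-4-hydroxy-2,3-dimethoxycyclobut-2-en-1-one (racemic) | COC1=C(OC)C(O)(/C=C\Oc2c(OC)cc(Oc3c(OC)cc(OC)cc3OC)cc2OC)C1=O
A4 | alternative 2 | 5-[2,6-dimethoxy-4-(2,4,6-trimethoxyphenoxy)phenoxy]-2,3-dimethoxybenzene-1,4-diol | COc1c(O)cc(Oc2c(OC)cc(Oc3c(OC)cc(OC)cc3OC)cc2OC)c(O)c1OC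
A5 | alternative 3 | undecaformyl heptaaryl hexaether with seven methyl ethers | COc1cc(C=O)c(Oc2cc(C=O)c(Oc3cc(C=O)c(OC)c(C=O)c3Oc3cc(OC)c(C=O)c(Oc4cc(C=O)c(OC)c(C=O)c4Oc4cc(C=O)c(Oc5cc(OC)c(OC)c(OC)c5)c(C=O)c4)c3)c(C=O)c2)c(C=O)c1
A6 | alternative 3 | undecaphenol heptamer with seven methyl ethers | COc1cc(O)c(Oc2cc(O)c(Oc3cc(O)c(OC)c(O)c3Oc3cc(OC)c(O)c(Oc4cc(O)c(OC)c(O)c4Oc4cc(O)c(Oc5cc(OC)c(OC)c(OC)c5)c(O)c4)c3)c(O)c2)c(O)c1
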